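Late in Thursday's run Z stands still: 31.7% at 8.00 h, 32.0% at 50.0 h, with readings scattering by 0.5 percentage points. So what I watch is the first hours.

| setting | Thursday's | Tuesday's | flask |
|---|---|---|---|
| G | 0.10 M | 0.10 M | 0.10 M |
| X | 50 µM | 34 µM | 50 µM |
| remark | the very flask that is asked about, followed so far | run made earlier |  |
| time |  |  | 3.0 d |

- Thursday's (time / h: Z / %): 3.00: 31.8; 8.00: 31.7; 15.0: 31.9; 25.0: 31.8; 40.0: 32.0; 50.0: 32.0; 60.0: 30.9
- Tuesday's (time / h: Z / %): 0.167: 28.4; 0.417: 36.5; 0.833: 34.3; 1.33: 34.4; 1.50: 34.2; 2.00: 33.4; 3.00: 33.3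

(scatter of a reading: 0.5 percentage points)

- percentages count the G that a species holds: one E counts as two
- Z is meant together with its J
- solid, in amounts per volume of the solution: J
- additions bring no volume worth counting
- steps under discussion: 2 G -> E; J <-> Z; Z + X <-> D + X; G + X <-> Z + X; X -> L; D + X <-> G + X

- ash: at 3.0 d add X, 50.0% of the amount charged, then wait 40 h
- maple: change nothing and wait 40 h more
- oak: at 3.0 d add G, 50.0% of the amount charged, then wait 40 h

1. Z, in percent of the G first charged, at 3.0 d
2. the option that brings most further Z ("none" if no option brings more than 2 percentage points) (ash / maple / oak / none)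
3. Z present, in percent of the G first charged, after ash
4. Z present, in percent of the G first charged, after maple

A stop at equilibrium would not depend on the amount of catalyst. But at 3.00 h Thursday's flask, with 50 µM of X, reads 31.8%, lower than Tuesday's 33.3% with 34 µM. So I read X as passing into L, leaving a frozen mixture (kinetic, not thermodynamic, control). Tuesday's Z goes from 34.3% to 33.4% by 2.00 h, then reads 33.3%; I take that time as two lifetimes, so the lifetime of X is τ = 1.00 h, a rough reading. My rule is n, the number of lifetimes elapsed, time divided by τ: at 3.0 d, n = 72.0. Hardly any X then works, so I expect maple and oak to change nothing and Z to stay near Thursday's plateau. Ash brings 25.0 µM of fresh X, and more X went with less Z, so I expect ash to lower Z.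

The forecast gives 31.7%, 31.5% after maple, 30% after ash and best none, holding that “the plateau is a dead catalyst, not equilibrium”.

The flask gives 31.5%, 31.5% after maple and 28.9% after ash; oak brings 0 points, so best is none.

    2 G → E (k = 8.78 × 10⁻⁴ L mol⁻¹ min⁻¹)
    J ⇌ Z, rate k2*(cs2 - [Z]) while solid is left; crystals form when [Z] > cs2 (solubility = 0.0880 M, k = 0.233 min⁻¹)
    Z + X ⇌ D + X, rate k3*[X]*[Z] forward; the back reaction follows from the equilibrium constant (K = 1.70, k = 212 L mol⁻¹ min⁻¹)
    G + X ⇌ Z + X, rate k4*[G]*[X] forward; the back reaction follows from the equilibrium constant (K = 1.39, k = 1830 L mol⁻¹ min⁻¹)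
    X → L (k = 0.0272 min⁻¹)
    D + X ⇌ G + X, rate k6*[X]*[D] forward; the back reaction follows from the equilibrium constant (k = 567 L mol⁻¹ min⁻¹)

Dissolved Z has a half-life of 1.1 h by its forward step alone with X as charged, shorter than 3.0 d, yet by that time the constant of X → L counts n = 118 lifetimes, and 0% of the catalyst can turn over. At 20 h, the same constant gives n = 32.6, and that reading gives Z 31.5%.

The earlier runs and the new flask were computed on assumed constants; scatter was added.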